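## Retrosynthetic overview

1. The target is disconnected first at the second C8 methyl (dearomatisation of ring A, done last) and then at the C6–acyl bond, which comes from lithiation of the only aryl C–H and the N-methoxy-N-methylamide of (R)-2-methylbutanoic acid.
2. Ring B is opened at C3=C4 by ring-closing olefin metathesis of a 2-(linalyloxy)styrene. The strategy rests on C2 of ring B (O1–C2–C3=C4–C4a=C8a): it carries O1, a methyl, the 4-methylpent-3-enyl chain and the vinylic C3, the same four groups as the carbinol carbon of (R)-linalool, so C2 is taken from the chiral pool and only the C3=C4 alkene has to be made.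
3. The aryl–O1 bond comes from displacement of fluoride on an ortho-fluorobenzaldehyde by (R)-linalyl oxide, which leaves C2 untouched; the formyl group activates the displacement and is then methylenated to the styrene.
4. The arene comes from 1-fluoro-3,5-dimethoxybenzene by formylation, deoxygenation to methyl and a second formylation; the methyl ethers are then exchanged for MOM ethers so the phenols can be freed late without a boron halide.
5. Ring order: ring A is the benzene ring of the starting fluoroarene, ring B is closed in the key step, and ring A is dearomatised in the final step.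

Key step: step 8

Assumption: both phenol oxygens are carried as methoxymethyl ethers from step 5 onward, because cleaving aryl methyl ethers with a boron halide after acylation would expose the tertiary allylic C2–O1 ether, the trisubstituted alkene and the α-stereogenic ketone to a strong Lewis acid; both formylations are taken to occur ortho to fluorine, as expected for 5-substituted 1,3-dimethoxybenzenes.

## Route

Step 1
Reactants: 1 1-fluoro-3,5-dimethoxybenzene
Product: 3 2-fluoro-4,6-dimethoxybenzaldehyde, via aryl iminium chloride 2 (not isolated)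
Conditions: POCl3, DMF, 0 °C → 70 °C; then ice-water
Reagents that add atoms: N,N-dimethylformamide, CN(C)C=O; water, O
Why: Vilsmeier–Haack formylation should go to C2, which is para to one methoxy group, ortho to the other and flanked only by the small fluorine, in preference to C4 between the two methoxy groups, and a minor regioisomer would be removed by crystallisation.

Step 2
Reactants: 3 2-fluoro-4,6-dimethoxybenzaldehyde
Product: 5 1-fluoro-3,5-dimethoxy-2-methylbenzene, via benzylic alcohol 4 (not isolated)
Conditions: Et3SiH, CF3CO2H, CH2Cl2, 0 °C → rt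
Reagents that add atoms: none
Why: Ionic hydrogenation of an electron-rich benzaldehyde passes through the benzylic alcohol and the ortho/para-methoxy-stabilised benzylic cation to the methylarene, and it avoids hydrazine-based deoxygenation, which would displace the ortho fluorine.

Step 3
Reactants: 5 1-fluoro-3,5-dimethoxy-2-methylbenzene
Product: 7 2-fluoro-4,6-dimethoxy-3-methylbenzaldehyde, via aryl iminium chloride 6 (not isolated)
Conditions: POCl3, DMF, 0 °C → 80 °C; then ice-water
Reagents that add atoms: N,N-dimethylformamide, CN(C)C=O; water, O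
Why: A second Vilsmeier–Haack formylation should take C6, the remaining position ortho to fluorine and para to the C3 methoxy group, because the other free position lies between two methoxy groups whose methyls are both turned toward it (the C3 methoxy being pushed that way by the adjacent methyl).

Step 4
Reactants: 7 2-fluoro-4,6-dimethoxy-3-methylbenzaldehyde
Product: 9 2-fluoro-4,6-dihydroxy-3-methylbenzaldehyde, via bis(dibromoboryl) ether 8 (not isolated)
Conditions: BBr3, CH2Cl2, −78 °C → rt; then H2O
Reagents that add atoms: none
Why: Lewis acid cleavage of both aryl methyl ethers with boron tribromide is done here, where no acid-sensitive group is present, and aqueous work-up returns the free phenols and the aldehyde.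

Step 5
Reactants: 9 2-fluoro-4,6-dihydroxy-3-methylbenzaldehyde
Product: 11 2-fluoro-4,6-bis(methoxymethoxy)-3-methylbenzaldehyde, via disodium bis-phenoxide 10 (not isolated)
Conditions: NaH, DMF, 0 °C; then MOMCl, 0 °C → rt
Reagents that add atoms: chloromethyl methyl ether, COCCl
Why: Williamson-type O-alkylation of the pre-formed bis-phenoxide protects both phenols, the sodium salt being needed for the hydrogen-bonded ortho hydroxyl, as base-stable acetals that later direct lithiation and are removed by mild acid.

Step 6
Reactants: 11 2-fluoro-4,6-bis(methoxymethoxy)-3-methylbenzaldehyde; 12 (R)-linalool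
Product: 14 2-{[(3R)-3,7-dimethylocta-1,6-dien-3-yl]oxy}-4,6-bis(methoxymethoxy)-3-methylbenzaldehyde, via potassium (R)-linalyl oxide 13 (not isolated)
Conditions: 12, KH, THF, 0 °C → rt; then 11, 18-crown-6, THF, 0 °C → 45 °C
Reagents that add atoms: none
Why: Nucleophilic aromatic substitution (addition–elimination) of fluoride by the tertiary alkoxide is activated by the ortho formyl group and not opposed by the two meta alkoxy groups, and because only the aryl–oxygen bond is formed the carbinol carbon of (R)-linalool keeps its configuration and becomes C2 of the target.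

Step 7
Reactants: 14 2-{[(3R)-3,7-dimethylocta-1,6-dien-3-yl]oxy}-4,6-bis(methoxymethoxy)-3-methylbenzaldehyde
Product: 15 2-{[(3R)-3,7-dimethylocta-1,6-dien-3-yl]oxy}-1-ethenyl-4,6-bis(methoxymethoxy)-3-methylbenzene
Conditions: Ph3PCH3Br, KOtBu, THF, 0 °C → rt
Reagents that add atoms: methyltriphenylphosphonium bromide, C[P+](c1ccccc1)(c1ccccc1)c1ccccc1.[Br-]
Why: Wittig methylenation converts the hindered, non-enolisable aldehyde into the styrene under basic conditions that leave the tertiary allyl aryl ether and the MOM acetals intact.

Step 8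
Reactants: 15 2-{[(3R)-3,7-dimethylocta-1,6-dien-3-yl]oxy}-1-ethenyl-4,6-bis(methoxymethoxy)-3-methylbenzene
Product: 16 (2R)-5,7-bis(methoxymethoxy)-2,8-dimethyl-2-(4-methylpent-3-en-1-yl)-2H-chromene
Conditions: (H2IMes)(PCy3)Cl2Ru=CHPh (second-generation Grubbs catalyst, 5 mol%), CH2Cl2 (0.01 M), 40 °C, argon sparge
Reagents that add atoms: none
Why: Ring-closing olefin metathesis: the carbene of (H2IMes)(PCy3)Cl2Ru=CHPh exchanges with the terminal styrene CH=CH2 to give (H2IMes)Cl2Ru=CH–Ar, which adds intramolecularly by [2+2] cycloaddition to the vinyl group on the quaternary carbinol carbon, and cycloreversion of the four-membered metallacycle releases the chromene and (H2IMes)Cl2Ru=CH2, ethylene being swept out. The closest known reaction type is the metathesis closure of 2-(1,1-disubstituted allyloxy)styrenes to 2,2-disubstituted 2H-chromenes. Ring B is closed as a six-membered ring by forming the endocyclic, necessarily cis C3=C4 double bond. No stereocentre is created and no bond to C2 is made or broken, so the (R) configuration brought in from linalool is retained. The selectivity needed is closure onto the styrene partner and not cyclopentene formation between the C2 vinyl and the trisubstituted side-chain alkene, the pathway linalool itself follows. The catalyst should load much faster on the styrene than on the vinyl next to the quaternary centre, which here lacks the free hydroxyl that speeds the linalool closure, and the trisubstituted alkene is a poor partner for the aryl-substituted carbene.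

Step 9
Reactants: 17 (R)-2-methylbutanoic acid
Product: 19 (2R)-N-methoxy-N,2-dimethylbutanamide, via acyl imidazolide 18 (not isolated)
Conditions: 1,1'-carbonyldiimidazole (CDI), CH2Cl2, 0 °C → rt; then MeNHOMe·HCl, rt
Reagents that add atoms: N,O-dimethylhydroxylamine hydrochloride, CNOC.Cl
Why: Weinreb amide synthesis through the acyl imidazolide avoids the acid chloride/amine base combination, so the α-stereocentre should not epimerise through a ketene or enol.

Step 10
Reactants: 16 (2R)-5,7-bis(methoxymethoxy)-2,8-dimethyl-2-(4-methylpent-3-en-1-yl)-2H-chromene; 19 (2R)-N-methoxy-N,2-dimethylbutanamide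
Product: 22 (2R)-1-[(2R)-5,7-bis(methoxymethoxy)-2,8-dimethyl-2-(4-methylpent-3-en-1-yl)-2H-chromen-6-yl]-2-methylbutan-1-one, via aryllithium 20 (not isolated), via lithium hemiaminal adduct 21 (not isolated)
Conditions: n-BuLi, THF, 0 °C; then 19, −78 °C → 0 °C; aq. NH4Cl
Reagents that add atoms: none
Why: Directed ortho-metalation occurs at C6, the only aryl C–H and the position between the two MOM ethers, and the aryllithium adds once to the Weinreb amide to give a chelated tetrahedral adduct that collapses to the ketone only on quench (Weinreb ketone synthesis), so the α-stereogenic ketone never meets the base.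

Step 11
Reactants: 22 (2R)-1-[(2R)-5,7-bis(methoxymethoxy)-2,8-dimethyl-2-(4-methylpent-3-en-1-yl)-2H-chromen-6-yl]-2-methylbutan-1-one
Product: 23 (2R)-1-[(2R)-5,7-dihydroxy-2,8-dimethyl-2-(4-methylpent-3-en-1-yl)-2H-chromen-6-yl]-2-methylbutan-1-one
Conditions: aq. HCl (cat.), MeOH, rt
Reagents that add atoms: none
Why: Acid-catalysed acetal methanolysis removes both MOM groups, each ortho to the carbonyl and therefore labile to dilute acid at room temperature, while the C2–O1 ether (its oxygen para to the acyl group and poorly basic), the side-chain alkene and the α-stereocentre should persist.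

Step 12
Reactants: 23 (2R)-1-[(2R)-5,7-dihydroxy-2,8-dimethyl-2-(4-methylpent-3-en-1-yl)-2H-chromen-6-yl]-2-methylbutan-1-one
Product: 25 (2R)-5-hydroxy-2,8,8-trimethyl-6-[(2R)-2-methylbutanoyl]-2-(4-methylpent-3-en-1-yl)-2H-chromen-7(8H)-one, via sodium phenoxide 24 (not isolated)
Conditions: NaOMe, MeI, MeOH, 0 °C → rt; pH 4 work-up
Reagents that add atoms: iodomethane, CI
Why: Base-mediated dearomative C-methylation of an acylphloroglucinol (the alkylation that gives acylfilicinic acids) should occur at C8, the only non-acylated ring carbon ortho and para to the phenoxide oxygens, since methanol solvates the oxygen and favours attack through carbon; the cyclohexadienone formed cannot re-aromatise, no stereocentre is created, the anionic enolate shields the side-chain α-carbon from epimerisation, and keeping the mixture at or below room temperature should keep the dearomatised 2H-pyran from opening by oxa-6π ring opening.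

## Compound list

1 | 1-fluoro-3,5-dimethoxybenzene | COc1cc(F)cc(OC)c1 | starting material
2 | N-[(2-fluoro-4,6-dimethoxyphenyl)methylidene]-N-methylmethanaminium chloride | C[N+](C)=Cc1c(F)cc(OC)cc1OC.[Cl-] | intermediate
3 | 2-fluoro-4,6-dimethoxybenzaldehyde | O=Cc1c(F)cc(OC)cc1OC | intermediate
4 | (2-fluoro-4,6-dimethoxyphenyl)methanol | OCc1c(F)cc(OC)cc1OC | intermediate
5 | 1-fluoro-3,5-dimethoxy-2-methylbenzene | Cc1c(F)cc(OC)cc1OC | intermediate
6 | N-[(2-fluoro-4,6-dimethoxy-3-methylphenyl)methylidene]-N-methylmethanaminium chloride | C[N+](C)=Cc1c(F)c(C)c(OC)cc1OC.[Cl-] | intermediate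
7 | 2-fluoro-4,6-dimethoxy-3-methylbenzaldehyde | O=Cc1c(F)c(C)c(OC)cc1OC | intermediate
8 | 2-fluoro-4,6-bis[(dibromoboranyl)oxy]-3-methylbenzaldehyde | O=Cc1c(F)c(C)c(OB(Br)Br)cc1OB(Br)Br | intermediate
9 | 2-fluoro-4,6-dihydroxy-3-methylbenzaldehyde | O=Cc1c(F)c(C)c(O)cc1O | intermediate
10 | disodium 5-fluoro-4-formyl-6-methylbenzene-1,3-diolate | O=Cc1c(F)c(C)c([O-])cc1[O-].[Na+].[Na+] | intermediate
11 | 2-fluoro-4,6-bis(methoxymethoxy)-3-methylbenzaldehyde | O=Cc1c(F)c(C)c(OCOC)cc1OCOC | intermediate
12 | (R)-linalool, (3R)-3,7-dimethylocta-1,6-dien-3-ol | CC(C)=CCC[C@@](C)(O)C=C | starting material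
13 | potassium (3R)-3,7-dimethylocta-1,6-dien-3-olate | CC(C)=CCC[C@@](C)([O-])C=C.[K+] | intermediate
14 | 2-{[(3R)-3,7-dimethylocta-1,6-dien-3-yl]oxy}-4,6-bis(methoxymethoxy)-3-methylbenzaldehyde | O=Cc1c(O[C@](C)(CCC=C(C)C)C=C)c(C)c(OCOC)cc1OCOC | intermediate
15 | 2-{[(3R)-3,7-dimethylocta-1,6-dien-3-yl]oxy}-1-ethenyl-4,6-bis(methoxymethoxy)-3-methylbenzene | C=Cc1c(O[C@](C)(CCC=C(C)C)C=C)c(C)c(OCOC)cc1OCOC | intermediate
16 | (2R)-5,7-bis(methoxymethoxy)-2,8-dimethyl-2-(4-methylpent-3-en-1-yl)-2H-chromene | COCOc1cc(OCOC)c2c(c1C)O[C@](C)(CCC=C(C)C)C=C2 | intermediate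
17 | (R)-2-methylbutanoic acid | CC[C@@H](C)C(=O)O | starting material
18 | (2R)-1-(1H-imidazol-1-yl)-2-methylbutan-1-one | CC[C@@H](C)C(=O)n1ccnc1 | intermediate
19 | (2R)-N-methoxy-N,2-dimethylbutanamide | CC[C@@H](C)C(=O)N(C)OC | intermediate
20 | [(2R)-5,7-bis(methoxymethoxy)-2,8-dimethyl-2-(4-methylpent-3-en-1-yl)-2H-chromen-6-yl]lithium | COCOc1c([Li])c(OCOC)c2c(c1C)O[C@](C)(CCC=C(C)C)C=C2 | intermediate
21 | lithium (2R)-1-[(2R)-5,7-bis(methoxymethoxy)-2,8-dimethyl-2-(4-methylpent-3-en-1-yl)-2H-chromen-6-yl]-1-[methoxy(methyl)amino]-2-methylbutan-1-olate | CC[C@@H](C)C(O[Li])(N(C)OC)c1c(OCOC)c(C)c2O[C@](C)(CCC=C(C)C)C=Cc2c1OCOC | intermediate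
22 | (2R)-1-[(2R)-5,7-bis(methoxymethoxy)-2,8-dimethyl-2-(4-methylpent-3-en-1-yl)-2H-chromen-6-yl]-2-methylbutan-1-one | CC[C@@H](C)C(=O)c1c(OCOC)c(C)c2O[C@](C)(CCC=C(C)C)C=Cc2c1OCOC | intermediate
23 | (2R)-1-[(2R)-5,7-dihydroxy-2,8-dimethyl-2-(4-methylpent-3-en-1-yl)-2H-chromen-6-yl]-2-methylbutan-1-one | CC[C@@H](C)C(=O)c1c(O)c(C)c2O[C@](C)(CCC=C(C)C)C=Cc2c1O | intermediate
24 | sodium (2R)-5-hydroxy-2,8-dimethyl-6-[(2R)-2-methylbutanoyl]-2-(4-methylpent-3-en-1-yl)-2H-chromen-7-olate | CC[C@@H](C)C(=O)c1c([O-])c(C)c2O[C@](C)(CCC=C(C)C)C=Cc2c1O.[Na+] | intermediate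
25 | (2R)-5-hydroxy-2,8,8-trimethyl-6-[(2R)-2-methylbutanoyl]-2-(4-methylpent-3-en-1-yl)-2H-chromen-7(8H)-one | CC[C@@H](C)C(=O)C1=C(O)C2=C(O[C@](C)(CCC=C(C)C)C=C2)C(C)(C)C1=O | target

## Step count and risks

Total step count: 12. Longest linear sequence: 11 steps (steps 1–8 and 10–12 from compound 1); step 9 is a one-step branch.

Steps most likely to fail:

1. Step 6 (fluoride displacement). The bulky tertiary alkoxide may add reversibly to the formyl group while attack at the fluorine-bearing carbon, flanked by methyl and formyl, stays slow; on warming, hydride transfer from the hemiacetal alkoxide or aromatic Claisen rearrangement of the product ether toward the free para position could then take over. The fallback sets out from 11 and replaces the activating group. The aldehyde is oxidised with I2 and aqueous NH3 in THF to 2-fluoro-4,6-bis(methoxymethoxy)-3-methylbenzonitrile F1, whose linear cyano group activates more strongly and cannot trap the alkoxide. Alkoxide 13 (from 12 and KH) should then displace fluoride at or below room temperature to give 2-{[(3R)-3,7-dimethylocta-1,6-dien-3-yl]oxy}-4,6-bis(methoxymethoxy)-3-methylbenzonitrile F2. Reduction with i-Bu2AlH in toluene at −78 °C and hydrolysis of the aldimine with aqueous potassium sodium tartrate returns to the route at 14.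

2. Step 8 (ring-closing metathesis). The metal carbene may form on the vinyl at the quaternary carbon and close onto the trisubstituted side-chain alkene, expelling isobutene and giving a cyclopentenyl aryl ether in place of ring B. The fallback sets out from 15 and masks the competing alkene. One equivalent of mCPBA with NaHCO3 in CH2Cl2 at −20 °C should epoxidise the trialkyl-substituted alkene, the most nucleophilic of the three, to 2-{[(3R)-5-(3,3-dimethyloxiran-2-yl)-3-methylpent-1-en-3-yl]oxy}-1-ethenyl-4,6-bis(methoxymethoxy)-3-methylbenzene F3 (epoxide epimers, of no consequence). The same metathesis conditions then can only close ring B, giving (2R)-2-[2-(3,3-dimethyloxiran-2-yl)ethyl]-5,7-bis(methoxymethoxy)-2,8-dimethyl-2H-chromene F4. Deoxygenation of the epoxide with the low-valent tungsten reagent from WCl6 and n-BuLi in THF restores the alkene and returns to the route at 16.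

3. Step 10 (acylation). The di-ortho-substituted aryllithium may deprotonate the α-branched amide or attack its N-methoxy group instead of adding to the carbonyl, which would return protonated 16. The fallback sets out from aryllithium 20 (made from 16 as in step 10) and amide 19. Amide 19 is reduced with LiAlH4 in THF at −78 °C to (R)-2-methylbutanal F5, used at once as a cold solution to limit α-epimerisation. Addition of 20 at −78 °C gives (2R)-1-[(2R)-5,7-bis(methoxymethoxy)-2,8-dimethyl-2-(4-methylpent-3-en-1-yl)-2H-chromen-6-yl]-2-methylbutan-1-ol F6 as a mixture of carbinol epimers. Oxidation with Dess–Martin periodinane and NaHCO3 in CH2Cl2 returns to the route at 22.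

## Further compounds

F1 | step 6 | 2-fluoro-4,6-bis(methoxymethoxy)-3-methylbenzonitrile | N#Cc1c(F)c(C)c(OCOC)cc1OCOC
F2 | step 6 | 2-{[(3R)-3,7-dimethylocta-1,6-dien-3-yl]oxy}-4,6-bis(methoxymethoxy)-3-methylbenzonitrile | N#Cc1c(O[C@](C)(CCC=C(C)C)C=C)c(C)c(OCOC)cc1OCOC
F3 | step 8 | 2-{[(3R)-5-(3,3-dimethyloxiran-2-yl)-3-methylpent-1-en-3-yl]oxy}-1-ethenyl-4,6-bis(methoxymethoxy)-3-methylbenzene | C=Cc1c(O[C@](C)(CCC2OC2(C)C)C=C)c(C)c(OCOC)cc1OCOC
F4 | step 8 | (2R)-2-[2-(3,3-dimethyloxiran-2-yl)ethyl]-5,7-bis(methoxymethoxy)-2,8-dimethyl-2H-chromene | COCOc1cc(OCOC)c2c(c1C)O[C@](C)(CCC1OC1(C)C)C=C2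
F5 | step 10 | (R)-2-methylbutanal | CC[C@@H](C)C=O
F6 | step 10 | (2R)-1-[(2R)-5,7-bis(methoxymethoxy)-2,8-dimethyl-2-(4-methylpent-3-en-1-yl)-2H-chromen-6-yl]-2-methylbutan-1-ol | CC[C@@H](C)C(O)c1c(OCOC)c(C)c2O[C@](C)(CCC=C(C)C)C=Cc2c1OCOC
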